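All constants were chosen freely; what happens was integrated by code.

Count turnovers.

    starting material + free enzyme ⇌ first complex (K1 = 47 /M, k1 = 71000 /M/s)
    first complex → loaded enzyme + first product (k2 = 220 /s)
    second substrate + loaded enzyme ⇌ second complex (K3 = 63 /M, k3 = 46000 /M/s)
    second complex → free enzyme + target (k4 = 67 /s)
    2 second substrate → homo dimer (k5 = 0.048 /M/s)
    starting material + first product ⇌ idle adduct, settled at all times (K6 = 16 /M)
    scavenger + first product → scavenged by-product (k7 = 0.27 /M/s)

| setting | Thursday's | Saturday's | Tuesday's |
|---|---|---|---|
| starting material | 33 mM | 33 mM | 33 mM (fed, over 10 min) |
| second substrate | 0.500 equiv | 0.500 equiv (fed, over 10 min) | 0.500 equiv |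
| scavenger | 1.20 equiv | 1.20 equiv | 1.20 equiv |
| free enzyme | 0.01 mol% | 0.01 mol% | 0.01 mol% |
| time | 12 min | 12 min | 12 min |
| remark | everything together at the start | all else is in the flask from the start; the feed brings no volume worth counting | all else is in the flask from the start; the feed brings no volume worth counting |

- amounts and yields of first product count idle adduct too
- for a step with 2 of a species take k times the square, and two of it per event
- run time (Thursday's): 12 min

1. the flask with the highest amount of target, in percent of the starting material charged ("all alike" if they lie within 1.5 percentage points) (Thursday's / Saturday's / Tuesday's / all alike)
2. final target, as a percentage of the starting material charged, in Thursday's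
3. final target, as a percentage of the starting material charged, in Saturday's
4. final target, as a percentage of the starting material charged, in Tuesday's

Two numbers here refuse to go together. At its ceiling an enzyme could make 48200 turnovers in a run of 12 min, and the charge of second substrate asks 5000, ten times fewer. Yet the homo dimer, whose first half-life at Thursday's charge is 10.5 min, is supposed to matter.

The ceiling holds only for an enzyme that never waits. In Thursday's I take loaded enzyme as the resting state, because starting material reaches free enzyme at about 298 /s, faster than second substrate reaches loaded enzyme, at about 63.8 /s. So each loaded enzyme turns at 3870 /M/s times the level of second substrate, flattening with a Michaelis constant of 17.3 mM, close to Thursday's charge of 16.5 mM.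

Set that against the dimer: the capture constant times the enzyme, over twice the dimer constant, gives 133 mM, the break-even level, at which enzyme and dimer, far from saturation, would eat second substrate equally fast. At any level the dimer's rate divided by the enzyme's is that level over break-even, times one plus the level over the Michaelis constant; this is a ratio of rates, and I use it as an approximate share of second substrate lost, which it is only while it is small.

Averaged over its fall, that ratio is 10.1% in Thursday's, so I expect about 44.9% target. Saturday's feed asks 8.33 /s per enzyme, which holds the level near 2.46 mM; the ratio there is 2.12%, so about 48.9% once finished. In Tuesday's the feed of starting material paces the enzyme, second substrate falls over about 5.00 min, and 15.8% goes, leaving 42.1%.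

The forecast says 44.4%, 46.7% and 41%, with Saturday's highest: “Feeding the second substrate keeps it near 3 mM so dimer nearly vanishes”. Its Saturday's figure stands below my finished one.

The simulation gives 44.8% for Thursday's, 47.0% for Saturday's and 40.6% for Tuesday's, so Saturday's leads. Homo dimer took 10.5% of Thursday's second substrate, more than the 1.92% of Saturday's. The forecast's 41% for Tuesday's fails if break-even falls: a neighbour of Tuesday's with 0.004 mol% of free enzyme has it at 53.2 mM, dimer took 27.8% there, and target ended at 32.5%.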